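**Plan**

Ring numbering used below: C1 = stereocenter carrying the side chain, C2 = CMe2, C3–C5 = the three ring CH2 groups, C6 = ring carbon of the exocyclic C=CH2.
Retrosynthesis cuts, in order: butenolide ← 3-alkylfuran; the chain bond between the ring-bound CH2 and the first allylic CH2 (sulfone anion + E-allylic bromide); C6=CH2 ← C6 ketone; ring bond C3–C4.
The C3–C4 cut is possible because C3 is a CH2 on the quaternary C2, so it can be a neopentyl-type radical released by decarboxylation (3,3-dimethylglutarate supplies C1–C3 and the carboxyl that is lost), while C4 becomes the β-carbon of a vinyl ketone once C6 is a ketone: a polarity-matched 6-endo-trig closure.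
Forward: Evans alkylation on the glutarate chain sets C1; vinyl ketone; decarboxylative radical ring closure; methylenation; sulfone; coupling with a furan-terminated C15 bromide made from geranyl chloride; desulfonylation; furan-to-butenolide oxidation.
Stereochemistry: the only stereocenter (C1, S) comes from (S)-4-benzyl-oxazolidinone; both E-alkenes come from geranyl chloride and the E-selective SeO2 oxidation.

Key step: step 8

**Route**

Step 1
Reactants: 1 3,3-dimethylglutaric anhydride
Product: 2 5-tert-butoxy-3,3-dimethyl-5-oxopentanoic acid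
Conditions: t-BuOK, THF, 0 °C to rt; then 1 M HCl
Reagents that add atoms: potassium tert-butoxide, CC(C)(C)[O-].[K+]
Why: Alcoholysis of a cyclic anhydride by an alkoxide; the anhydride is symmetric, so only one mono-ester can form.

Step 2
Reactants: 2 5-tert-butoxy-3,3-dimethyl-5-oxopentanoic acid; 3 (S)-4-benzyl-1,3-oxazolidin-2-one
Product: 5 tert-butyl 5-[(4S)-4-benzyl-2-oxo-1,3-oxazolidin-3-yl]-3,3-dimethyl-5-oxopentanoate, via mixed pivalic anhydride 4 (not isolated)
Conditions: PivCl, Et3N, THF, −20 °C; then 3, LiCl, −20 °C to rt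
Reagents that add atoms: none
Why: Mixed-anhydride N-acylation of the oxazolidinone; the auxiliary should attack the less hindered glutarate carbonyl of the pivalic mixed anhydride.

Step 3
Reactants: 5 tert-butyl 5-[(4S)-4-benzyl-2-oxo-1,3-oxazolidin-3-yl]-3,3-dimethyl-5-oxopentanoate
Product: 7 tert-butyl (4R)-5-[(4S)-4-benzyl-2-oxo-1,3-oxazolidin-3-yl]-4-[(benzyloxy)methyl]-3,3-dimethyl-5-oxopentanoate, via sodium Z-enolate 6 (not isolated)
Conditions: NaHMDS, THF, −78 °C; then BnOCH2Cl, −78 to −30 °C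
Reagents that add atoms: benzyl chloromethyl ether, ClCOCc1ccccc1
Why: Evans asymmetric alkylation: the imide α-CH2 is deprotonated in preference to the ester α-CH2, and the small, reactive electrophile should add to the chelated Z-enolate on the face opposite the benzyl group, which sets C1 (R descriptor here, S in the target after the priority change).

Step 4
Reactants: 7 tert-butyl (4R)-5-[(4S)-4-benzyl-2-oxo-1,3-oxazolidin-3-yl]-4-[(benzyloxy)methyl]-3,3-dimethyl-5-oxopentanoate
Product: 8 (2R)-2-[(benzyloxy)methyl]-5-tert-butoxy-3,3-dimethyl-5-oxopentanoic acid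
Conditions: LiOH, H2O2, THF/H2O, 0 °C; then Na2SO3; then 1 M HCl
Reagents that add atoms: hydrogen peroxide, OO
Why: Auxiliary removal with hydroperoxide anion, which attacks the exocyclic imide carbonyl even in hindered imides without epimerising the α-center; the tert-butyl ester is stable to LiOH at 0 °C.

Step 5
Reactants: 8 (2R)-2-[(benzyloxy)methyl]-5-tert-butoxy-3,3-dimethyl-5-oxopentanoic acid
Product: 9 tert-butyl (4R)-4-[(benzyloxy)methyl]-5-[methoxy(methyl)amino]-3,3-dimethyl-5-oxopentanoate
Conditions: MeNHOMe·HCl, EDC·HCl, HOBt (cat.), N-methylmorpholine, CH2Cl2, 0 °C to rt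
Reagents that add atoms: N,O-dimethylhydroxylamine hydrochloride, CNOC.Cl
Why: Carbodiimide-mediated amidation gives the Weinreb amide without touching the α-center.

Step 6
Reactants: 9 tert-butyl (4R)-4-[(benzyloxy)methyl]-5-[methoxy(methyl)amino]-3,3-dimethyl-5-oxopentanoate
Product: 10 tert-butyl (4R)-4-[(benzyloxy)methyl]-3,3-dimethyl-5-oxohept-6-enoate
Conditions: CH2=CHMgBr, THF, −78 to 0 °C; inverse quench into cold 1 M HCl
Reagents that add atoms: vinylmagnesium bromide, C=C[Mg]Br
Why: Weinreb ketone synthesis: the chelated tetrahedral adduct prevents over-addition, the acidic quench keeps the released amine from adding to the vinyl ketone, and the tert-butyl ester is slow toward the Grignard reagent.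

Step 7
Reactants: 10 tert-butyl (4R)-4-[(benzyloxy)methyl]-3,3-dimethyl-5-oxohept-6-enoate
Product: 11 (4R)-4-[(benzyloxy)methyl]-3,3-dimethyl-5-oxohept-6-enoic acid
Conditions: TFA, CH2Cl2, 0 °C to rt
Reagents that add atoms: none
Why: Acidolysis of the tert-butyl ester through the tert-butyl cation; enone and benzyl ether should survive TFA.

Step 8
Reactants: 11 (4R)-4-[(benzyloxy)methyl]-3,3-dimethyl-5-oxohept-6-enoic acid
Product: 13 (2R)-2-[(benzyloxy)methyl]-3,3-dimethylcyclohexan-1-one, via N-acyloxyphthalimide 12 (not isolated)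
Conditions: N-hydroxyphthalimide, DIC, CH2Cl2, 0 °C to rt (no amine base); then Ru(bpy)3(PF6)2 (1 mol %), Hantzsch ester (1.5 equiv), degassed CH2Cl2 (0.01 M), blue LEDs, rt
Reagents that add atoms: none
Why: The N-acyloxyphthalimide 12 accepts an electron from photoreduced Ru(bpy)3 (monovalent ruthenium, formed by reductive quenching with the Hantzsch ester), loses phthalimide anion and CO2, and gives the primary radical at C3 (target ring numbering), which adds to the terminal CH2 (C4) of the vinyl ketone; the α-keto radical at C5 then takes a hydrogen atom from the Hantzsch ester. The closest known reaction types are the decarboxylative Giese addition of redox-active esters and the 6-endo cyclisation of alkyl radicals onto vinyl ketones whose carbonyl lies inside the forming ring. The cyclohexanone ring closes in the 6-endo-trig mode. No new stereocenter is formed, and C1 (α to the ketone) should stay intact because the medium is neutral and the radical develops at C5, not at C1. The step needs 6-endo over 5-exo closure and ring closure faster than hydrogen capture or 1,6-hydrogen transfer from the benzylic ether: the nucleophilic radical is polarity-matched with the β-carbon and gives a stabilised α-keto radical, whereas 5-exo attack at the α-carbon would give a primary radical, and the gem-dimethyl group at C2 (Thorpe–Ingold effect) plus 0.01 M dilution favour cyclisation over bimolecular reduction. The neopentyl position of C3 rules out SN2-based precursors, which is why the carboxylate is the chosen radical source.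

Step 9
Reactants: 13 (2R)-2-[(benzyloxy)methyl]-3,3-dimethylcyclohexan-1-one
Product: 14 ({[(1S)-2,2-dimethyl-6-methylidenecyclohexyl]methoxy}methyl)benzene
Conditions: Zn, CH2Br2, TiCl4 (pre-formed reagent), THF/CH2Cl2, 0 °C to rt
Reagents that add atoms: dibromomethane, BrCBr
Why: Lombardo methylenation with a non-basic titanium–zinc methylene reagent should convert the hindered, enolisable ketone without epimerising C1 or eliminating the β-benzyloxy group.

Step 10
Reactants: 14 ({[(1S)-2,2-dimethyl-6-methylidenecyclohexyl]methoxy}methyl)benzene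
Product: 15 [(1S)-2,2-dimethyl-6-methylidenecyclohexyl]methanol ((S)-γ-cyclogeraniol)
Conditions: lithium 4,4'-di-tert-butylbiphenylide, THF, −78 °C; then NH4Cl
Reagents that add atoms: none
Why: Radical-anion (dissolving-metal type) cleavage of the benzyl ether leaves the isolated 1,1-disubstituted alkene untouched, which catalytic hydrogenolysis would not.

Step 11
Reactants: 15 [(1S)-2,2-dimethyl-6-methylidenecyclohexyl]methanol
Product: 16 {[(1S)-2,2-dimethyl-6-methylidenecyclohexyl]methyl}(phenyl)sulfane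
Conditions: PhSSPh, n-Bu3P, pyridine, rt to 50 °C
Reagents that add atoms: diphenyl disulfide, c1ccc(SSc2ccccc2)cc1
Why: Hata thioetherification: the alkoxyphosphonium salt of the primary alcohol is displaced by thiophenolate in an SN2 step that does not involve C1.

Step 12
Reactants: 16 {[(1S)-2,2-dimethyl-6-methylidenecyclohexyl]methyl}(phenyl)sulfane
Product: 17 ({[(1S)-2,2-dimethyl-6-methylidenecyclohexyl]methyl}sulfonyl)benzene
Conditions: (NH4)6Mo7O24·4H2O (cat.), 30% H2O2, EtOH, 0 °C to rt
Reagents that add atoms: hydrogen peroxide, OO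
Why: Molybdate-catalysed peroxide oxidation takes a sulfide to the sulfone much faster than it epoxidises an unactivated 1,1-disubstituted alkene.

Step 13
Reactants: 18 furan-3-ylmethanol
Product: 19 3-(chloromethyl)furan
Conditions: SOCl2, pyridine, Et2O, 0 °C
Reagents that add atoms: thionyl chloride, O=S(Cl)Cl
Why: Chlorodehydroxylation of a primary furylmethyl alcohol through the chlorosulfite and SN2 attack by chloride.

Step 14
Reactants: 19 3-(chloromethyl)furan; 20 geranyl chloride ((2E)-1-chloro-3,7-dimethylocta-2,6-diene)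
Product: 22 dendrolasin (3-[(3E)-4,8-dimethylnona-3,7-dien-1-yl]furan), via (furan-3-ylmethyl)magnesium chloride 21 (not isolated)
Conditions: Mg, THF, rt; then 20, Li2CuCl4 (3 mol %), THF, 0 °C
Reagents that add atoms: none
Why: Copper-catalysed Kochi–Schlosser-type coupling of a Grignard reagent with a primary allylic chloride; attack should occur at the CH2 terminus because the other allyl terminus is fully substituted, so the E-alkene is kept.

Step 15
Reactants: 22 dendrolasin
Product: 23 (2E,6E)-9-(furan-3-yl)-2,6-dimethylnona-2,6-dien-1-ol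
Conditions: SeO2 (cat.), t-BuOOH, salicylic acid (cat.), CH2Cl2, 0 °C to rt
Reagents that add atoms: tert-butyl hydroperoxide, CC(C)(C)OO
Why: Catalytic SeO2 allylic oxidation (ene reaction, then [2,3]-sigmatropic shift) is selective for the E-methyl of a terminal isopropylidene group and should give the E-allylic alcohol.

Step 16
Reactants: 23 (2E,6E)-9-(furan-3-yl)-2,6-dimethylnona-2,6-dien-1-ol
Product: 24 3-[(3E,7E)-9-bromo-4,8-dimethylnona-3,7-dien-1-yl]furan
Conditions: CBr4, PPh3, CH2Cl2, 0 °C
Reagents that add atoms: carbon tetrabromide, BrC(Br)(Br)Br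
Why: Appel bromination of the primary allylic alcohol under neutral conditions keeps alkene position and geometry and spares the furan.

Step 17
Reactants: 17 ({[(1S)-2,2-dimethyl-6-methylidenecyclohexyl]methyl}sulfonyl)benzene; 24 3-[(3E,7E)-9-bromo-4,8-dimethylnona-3,7-dien-1-yl]furan
Product: 26 3-[(3E,7E)-10-[(1S)-2,2-dimethyl-6-methylidenecyclohexyl]-4,8-dimethyl-10-(phenylsulfonyl)deca-3,7-dien-1-yl]furan (both epimers at the sulfone carbon), via α-lithio sulfone 25 (not isolated)
Conditions: n-BuLi, THF, −78 °C; then 24, −78 to 0 °C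
Reagents that add atoms: none
Why: Alkylation of an α-sulfonyl carbanion by a primary allylic bromide (SN2 at the CH2 terminus), the classical terpenoid chain coupling; alkene geometry is retained and the sulfone-bearing center is erased in the next step.

Step 18
Reactants: 26 3-[(3E,7E)-10-[(1S)-2,2-dimethyl-6-methylidenecyclohexyl]-4,8-dimethyl-10-(phenylsulfonyl)deca-3,7-dien-1-yl]furan
Product: 27 3-[(3E,7E)-10-[(1S)-2,2-dimethyl-6-methylidenecyclohexyl]-4,8-dimethyldeca-3,7-dien-1-yl]furan
Conditions: Na(Hg) (6% Na), Na2HPO4, MeOH/THF, −20 °C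
Reagents that add atoms: none
Why: Reductive desulfonylation by electron transfer from sodium amalgam in buffered methanol; isolated alkenes and the furan should not be reduced.

Step 19
Reactants: 27 3-[(3E,7E)-10-[(1S)-2,2-dimethyl-6-methylidenecyclohexyl]-4,8-dimethyldeca-3,7-dien-1-yl]furan
Product: 29 4-[(3E,7E)-10-[(1S)-2,2-dimethyl-6-methylidenecyclohexyl]-4,8-dimethyldeca-3,7-dien-1-yl]-5-hydroxyfuran-2(5H)-one (both lactol epimers), via furan endoperoxide 28 (not isolated)
Conditions: O2, tetraphenylporphyrin (cat.), visible light, i-Pr2NEt, CH2Cl2, −78 °C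
Reagents that add atoms: dioxygen, O=O
Why: Singlet-oxygen (4+2) cycloaddition to the furan is much faster than the ene reaction of trisubstituted alkenes at −78 °C, and Kornblum–DeLaMare-type opening of the endoperoxide by the hindered amine at the bridgehead C–H remote from the alkyl group should give the 4-alkyl-5-hydroxybutenolide regioisomer.

Step 20
Reactants: 29 4-[(3E,7E)-10-[(1S)-2,2-dimethyl-6-methylidenecyclohexyl]-4,8-dimethyldeca-3,7-dien-1-yl]-5-hydroxyfuran-2(5H)-one
Product: 31 4-[(3E,7E)-10-[(1S)-2,2-dimethyl-6-methylidenecyclohexyl]-4,8-dimethyldeca-3,7-dien-1-yl]furan-2(5H)-one (CNP0135567.1), via sodium hydroxy-enoate 30 (not isolated)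
Conditions: NaBH4, MeOH/THF, 0 °C; then 1 M HCl
Reagents that add atoms: none
Why: Borohydride reduces the ring-opened aldehyde tautomer of the lactol, and the Z-4-hydroxy-enoate relactonises on acidification; the conjugated lactone should not be reduced at 0 °C.

**Compound list**

1 | 3,3-dimethylglutaric anhydride (4,4-dimethyloxane-2,6-dione) | CC1(C)CC(=O)OC(=O)C1 | starting material
2 | 5-tert-butoxy-3,3-dimethyl-5-oxopentanoic acid | CC(C)(C)OC(=O)CC(C)(C)CC(=O)O | intermediate
3 | (S)-4-benzyl-1,3-oxazolidin-2-one | O=C1N[C@@H](Cc2ccccc2)CO1 | starting material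
4 | mixed anhydride of 2 with pivalic acid | CC(C)(C)OC(=O)CC(C)(C)CC(=O)OC(=O)C(C)(C)C | intermediate
5 | tert-butyl 5-[(4S)-4-benzyl-2-oxo-1,3-oxazolidin-3-yl]-3,3-dimethyl-5-oxopentanoate | CC(C)(C)OC(=O)CC(C)(C)CC(=O)N1C(=O)OC[C@@H]1Cc1ccccc1 | intermediate
6 | sodium Z-enolate of 5 | CC(C)(C)OC(=O)CC(C)(C)/C=C(\[O-])N1C(=O)OC[C@@H]1Cc1ccccc1.[Na+] | intermediate
7 | tert-butyl (4R)-5-[(4S)-4-benzyl-2-oxo-1,3-oxazolidin-3-yl]-4-[(benzyloxy)methyl]-3,3-dimethyl-5-oxopentanoate | CC(C)(C)OC(=O)CC(C)(C)[C@@H](C(=O)N1C(=O)OC[C@@H]1Cc1ccccc1)COCc1ccccc1 | intermediate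
8 | (2R)-2-[(benzyloxy)methyl]-5-tert-butoxy-3,3-dimethyl-5-oxopentanoic acid | CC(C)(C)OC(=O)CC(C)(C)[C@@H](C(=O)O)COCc1ccccc1 | intermediate
9 | tert-butyl (4R)-4-[(benzyloxy)methyl]-5-[methoxy(methyl)amino]-3,3-dimethyl-5-oxopentanoate | CC(C)(C)OC(=O)CC(C)(C)[C@@H](C(=O)N(C)OC)COCc1ccccc1 | intermediate
10 | tert-butyl (4R)-4-[(benzyloxy)methyl]-3,3-dimethyl-5-oxohept-6-enoate | CC(C)(C)OC(=O)CC(C)(C)[C@@H](C(=O)C=C)COCc1ccccc1 | intermediate
11 | (4R)-4-[(benzyloxy)methyl]-3,3-dimethyl-5-oxohept-6-enoic acid | OC(=O)CC(C)(C)[C@@H](C(=O)C=C)COCc1ccccc1 | intermediate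
12 | 1,3-dioxoisoindolin-2-yl (4R)-4-[(benzyloxy)methyl]-3,3-dimethyl-5-oxohept-6-enoate | O=C(CC(C)(C)[C@@H](C(=O)C=C)COCc1ccccc1)ON1C(=O)c2ccccc2C1=O | intermediate
13 | (2R)-2-[(benzyloxy)methyl]-3,3-dimethylcyclohexan-1-one | O=C1CCCC(C)(C)[C@@H]1COCc1ccccc1 | intermediate
14 | ({[(1S)-2,2-dimethyl-6-methylidenecyclohexyl]methoxy}methyl)benzene | C=C1CCCC(C)(C)[C@@H]1COCc1ccccc1 | intermediate
15 | [(1S)-2,2-dimethyl-6-methylidenecyclohexyl]methanol | C=C1CCCC(C)(C)[C@@H]1CO | intermediate
16 | {[(1S)-2,2-dimethyl-6-methylidenecyclohexyl]methyl}(phenyl)sulfane | C=C1CCCC(C)(C)[C@@H]1CSc1ccccc1 | intermediate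
17 | ({[(1S)-2,2-dimethyl-6-methylidenecyclohexyl]methyl}sulfonyl)benzene | C=C1CCCC(C)(C)[C@@H]1CS(=O)(=O)c1ccccc1 | intermediate
18 | furan-3-ylmethanol | OCc1ccoc1 | starting material
19 | 3-(chloromethyl)furan | ClCc1ccoc1 | intermediate
20 | geranyl chloride, (2E)-1-chloro-3,7-dimethylocta-2,6-diene | CC(C)=CCC/C(C)=C/CCl | starting material
21 | (furan-3-ylmethyl)magnesium chloride | Cl[Mg]Cc1ccoc1 | intermediate
22 | dendrolasin, 3-[(3E)-4,8-dimethylnona-3,7-dien-1-yl]furan | CC(C)=CCC/C(C)=C/CCc1ccoc1 | intermediate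
23 | (2E,6E)-9-(furan-3-yl)-2,6-dimethylnona-2,6-dien-1-ol | OC/C(C)=C/CC/C(C)=C/CCc1ccoc1 | intermediate
24 | 3-[(3E,7E)-9-bromo-4,8-dimethylnona-3,7-dien-1-yl]furan | BrC/C(C)=C/CC/C(C)=C/CCc1ccoc1 | intermediate
25 | α-lithio derivative of sulfone 17 | C=C1CCCC(C)(C)[C@@H]1C([Li])S(=O)(=O)c1ccccc1 | intermediate
26 | 3-[(3E,7E)-10-[(1S)-2,2-dimethyl-6-methylidenecyclohexyl]-4,8-dimethyl-10-(phenylsulfonyl)deca-3,7-dien-1-yl]furan | C=C1CCCC(C)(C)[C@@H]1C(C/C(C)=C/CC/C(C)=C/CCc1ccoc1)S(=O)(=O)c1ccccc1 | intermediate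
27 | 3-[(3E,7E)-10-[(1S)-2,2-dimethyl-6-methylidenecyclohexyl]-4,8-dimethyldeca-3,7-dien-1-yl]furan | C=C1CCCC(C)(C)[C@@H]1CC/C(C)=C/CC/C(C)=C/CCc1ccoc1 | intermediate
28 | furan endoperoxide of 27 (2,3,7-trioxabicyclo[2.2.1]hept-5-ene carrying the side chain on C5) | C=C1CCCC(C)(C)[C@@H]1CC/C(C)=C/CC/C(C)=C/CCC1=CC2OOC1O2 | intermediate
29 | 4-[(3E,7E)-10-[(1S)-2,2-dimethyl-6-methylidenecyclohexyl]-4,8-dimethyldeca-3,7-dien-1-yl]-5-hydroxyfuran-2(5H)-one | C=C1CCCC(C)(C)[C@@H]1CC/C(C)=C/CC/C(C)=C/CCC1=CC(=O)OC1O | intermediate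
30 | sodium (2Z,6E,10E)-13-[(1S)-2,2-dimethyl-6-methylidenecyclohexyl]-3-(hydroxymethyl)-7,11-dimethyltrideca-2,6,10-trienoate | C=C1CCCC(C)(C)[C@@H]1CC/C(C)=C/CC/C(C)=C/CC/C(CO)=C/C(=O)[O-].[Na+] | intermediate
31 | 4-[(3E,7E)-10-[(1S)-2,2-dimethyl-6-methylidenecyclohexyl]-4,8-dimethyldeca-3,7-dien-1-yl]furan-2(5H)-one | C=C1CCCC(C)(C)[C@@H]1CC/C(C)=C/CC/C(C)=C/CCC1=CC(=O)OC1 | target

**Count and risks**

Total step count: 20. Longest linear sequence: 16 steps (steps 1–12, then 17–20); steps 13–16 make the side-chain bromide in parallel.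

Risk 1, step 3. The enolate carbon sits next to a quaternary carbon, so alkylation may be slow and the enolate may decompose or lose facial selectivity on warming. Fallback, setting out from 5 and coming back at 10: enolisation of 5 with Bu2BOTf/Et3N and syn-aldol addition to acrolein should give tert-butyl (4S,5R)-4-{[(4S)-4-benzyl-2-oxo-1,3-oxazolidin-3-yl]carbonyl}-5-hydroxy-3,3-dimethylhept-6-enoate F1. Here the imide carbonyl becomes the ring-bound CH2 and acrolein supplies the enone carbons; the same (S)-auxiliary gives the same sense at C1 because the boron aldol uses the opposite enolate face to the chelated alkylation. LiBH4/MeOH at 0 °C removes the auxiliary reductively to tert-butyl (4R,5R)-5-hydroxy-4-(hydroxymethyl)-3,3-dimethylhept-6-enoate F2. Stannylene-mediated benzylation (Bu2SnO; then BnBr, CsF) of the primary hydroxyl gives tert-butyl (4R,5R)-4-[(benzyloxy)methyl]-5-hydroxy-3,3-dimethylhept-6-enoate F3, and Dess–Martin oxidation of the allylic alcohol gives 10. This path also avoids Grignard addition to a hindered Weinreb amide.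

Risk 2, step 8. The primary radical may capture hydrogen before it cyclises, close 5-exo, or translocate by 1,6-hydrogen transfer from the benzylic ether; N-hydroxyphthalimide may also add to the enone during activation. Fallback, setting out from 3 and coming back at 13, makes the same C3–C4 bond as an alkene by ring-closing metathesis. Acylation of 3 with commercial 3,3-dimethylpent-4-enoic acid (PivCl, Et3N, LiCl) gives (4S)-4-benzyl-3-(3,3-dimethylpent-4-enoyl)-1,3-oxazolidin-2-one F4. NaHMDS/BnOCH2Cl gives (4S)-4-benzyl-3-{(2R)-2-[(benzyloxy)methyl]-3,3-dimethylpent-4-enoyl}-1,3-oxazolidin-2-one F5. LiOH/H2O2 gives (2R)-2-[(benzyloxy)methyl]-3,3-dimethylpent-4-enoic acid F6. Amidation as in step 5 gives (2R)-2-[(benzyloxy)methyl]-N-methoxy-N,3,3-trimethylpent-4-enamide F7. Allylmagnesium bromide gives (5R)-5-[(benzyloxy)methyl]-6,6-dimethylocta-1,7-dien-4-one F8. Second-generation Grubbs catalyst in CH2Cl2 at 40 °C should close (6R)-6-[(benzyloxy)methyl]-5,5-dimethylcyclohex-3-en-1-one F9. Hydrogenation over Pd/C in EtOAc with a trace of pyridine, which spares the benzyl ether, gives 13.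

Risk 3, step 15. Allylic oxidation may also occur at the internal trisubstituted alkene, and the electron-rich furan may be degraded by the peroxide. Fallback, setting out from 19 and coming back at 23, installs the hydroxyl before the furan is attached. SeO2/t-BuOOH oxidation of commercial geranyl acetate, where the allylic acetate deactivates the 2,3-alkene, gives (2E,6E)-8-hydroxy-3,7-dimethylocta-2,6-dien-1-yl acetate F10. TBSCl/imidazole gives (2E,6E)-8-[(tert-butyldimethylsilyl)oxy]-3,7-dimethylocta-2,6-dien-1-yl acetate F11. Li2CuCl4-catalysed substitution of the allylic acetate by the Grignard reagent 21 (made from 19 as in step 14) gives tert-butyl{[(2E,6E)-9-(furan-3-yl)-2,6-dimethylnona-2,6-dien-1-yl]oxy}dimethylsilane F12, and TBAF in THF gives 23.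

**Further compounds**

F1 | step 3 | tert-butyl (4S,5R)-4-{[(4S)-4-benzyl-2-oxo-1,3-oxazolidin-3-yl]carbonyl}-5-hydroxy-3,3-dimethylhept-6-enoate | CC(C)(C)OC(=O)CC(C)(C)[C@@H]([C@H](O)C=C)C(=O)N1C(=O)OC[C@@H]1Cc1ccccc1
F2 | step 3 | tert-butyl (4R,5R)-5-hydroxy-4-(hydroxymethyl)-3,3-dimethylhept-6-enoate | CC(C)(C)OC(=O)CC(C)(C)[C@@H]([C@H](O)C=C)CO
F3 | step 3 | tert-butyl (4R,5R)-4-[(benzyloxy)methyl]-5-hydroxy-3,3-dimethylhept-6-enoate | CC(C)(C)OC(=O)CC(C)(C)[C@@H]([C@H](O)C=C)COCc1ccccc1
F4 | step 8 | (4S)-4-benzyl-3-(3,3-dimethylpent-4-enoyl)-1,3-oxazolidin-2-one | C=CC(C)(C)CC(=O)N1C(=O)OC[C@@H]1Cc1ccccc1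
F5 | step 8 | (4S)-4-benzyl-3-{(2R)-2-[(benzyloxy)methyl]-3,3-dimethylpent-4-enoyl}-1,3-oxazolidin-2-one | C=CC(C)(C)[C@@H](C(=O)N1C(=O)OC[C@@H]1Cc1ccccc1)COCc1ccccc1
F6 | step 8 | (2R)-2-[(benzyloxy)methyl]-3,3-dimethylpent-4-enoic acid | C=CC(C)(C)[C@@H](C(=O)O)COCc1ccccc1
F7 | step 8 | (2R)-2-[(benzyloxy)methyl]-N-methoxy-N,3,3-trimethylpent-4-enamide | C=CC(C)(C)[C@@H](C(=O)N(C)OC)COCc1ccccc1
F8 | step 8 | (5R)-5-[(benzyloxy)methyl]-6,6-dimethylocta-1,7-dien-4-one | C=CC(C)(C)[C@@H](C(=O)CC=C)COCc1ccccc1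
F9 | step 8 | (6R)-6-[(benzyloxy)methyl]-5,5-dimethylcyclohex-3-en-1-one | O=C1CC=CC(C)(C)[C@@H]1COCc1ccccc1
F10 | step 15 | (2E,6E)-8-hydroxy-3,7-dimethylocta-2,6-dien-1-yl acetate | CC(=O)OC/C=C(C)/CC/C=C(C)/CO
F11 | step 15 | (2E,6E)-8-[(tert-butyldimethylsilyl)oxy]-3,7-dimethylocta-2,6-dien-1-yl acetate | CC(=O)OC/C=C(C)/CC/C=C(C)/CO[Si](C)(C)C(C)(C)C
F12 | step 15 | tert-butyl{[(2E,6E)-9-(furan-3-yl)-2,6-dimethylnona-2,6-dien-1-yl]oxy}dimethylsilane | CC(C)(C)[Si](C)(C)OC/C(C)=C/CC/C(C)=C/CCc1ccoc1
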